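**Retrosynthetic overview**

1. Target 22 ⇐ 21 (two silyl ethers) ⇐ 19 by disconnection of C9–C10 in the ten-membered carbocycle. This is the only ring that is built and the last one closed, by an intramolecular nickel-catalysed reductive coupling of a C8–C9 oxirane with a C10 alkenyl iodide.
2. Enabling feature: the ring unit O8–C8–C9H2–C10(=C14H2) (C8, C9, C10 in the ring, C14 exocyclic) is a homoallylic alcohol, the retron of "terminal epoxide + 2-halo-1-alkene". The syn-1,3-diol C6/C8 with only O6 acylated is reached because the oxirane masks O8 while O6 is esterified.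
3. 19 ⇐ 17 + 18 (ester at O6) ⇐ 16 ⇐ 15: the C8–O8 bond and the C8 configuration come from an iodocarbonate cyclisation of an anti-homoallylic alcohol (temporary 1,3-dioxan-2-one, then temporary oxirane).
4. C6–C7 by catalytic asymmetric anti-selective γ-isopropylallylboration of aldehyde 5 with 8. C1–C10 by copper-catalysed coupling of iodide 12 with an α-silylvinyl Grignard reagent. C4 from (R)-linalool, whose vinyl group becomes C5–C6 and whose prenyl end is cut back to C1.
5. Order of rings: the benzene ring is bought (18); 1,3-dioxan-2-one (step 12, temporary) → oxirane (step 13, temporary) → ten-membered carbocycle (step 15, last).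

Key step: step 15

Remark: ring atoms are numbered as in germacranes (C10 carries the exocyclic C14H2, C1–C3 are CH2, C4 carries CH3 and OH, C5 is CH2, C6 carries the ester, C7 the isopropyl group, C8 the free OH, C9 is CH2); the target is then (4R,6R,7S,8S).
Remark: (R)-(−)-linalool of high enantiomeric purity, (S)-TRIP and 4-(tert-butyldimethylsilyloxy)benzoic acid 18 are taken as purchasable; every later stereocentre is set relative to C4, so minor isomers should separate as diastereomers.

**Route**

Step 1
Reactants: 1 (R)-(−)-linalool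
Product: 2 (3R)-3,7-dimethyl-3-(triethylsilyloxy)octa-1,6-diene
Conditions: TESOTf, 2,6-lutidine, CH2Cl2, −78 → 0 °C
Reagents that add atoms: triethylsilyl trifluoromethanesulfonate, CC[Si](CC)(CC)OS(=O)(=O)C(F)(F)F
Why: Silylation of the tertiary allylic alcohol with a silyl triflate and a hindered base is standard and masks O4 so that it cannot take part in the later halocyclisation; C4 is taken unchanged from the chiral pool.

Step 2
Reactants: 2 (3R)-3,7-dimethyl-3-(triethylsilyloxy)octa-1,6-diene
Product: 4 (3R)-3,7-dimethyl-3-(triethylsilyloxy)oct-6-en-1-ol, via B-alkyl-9-BBN adduct 3 (not isolated)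
Conditions: 9-BBN, THF, 0 °C → rt; then NaOH, H2O2, 0 °C
Reagents that add atoms: hydrogen peroxide, OO
Why: In this hydroboration–oxidation 9-BBN should add to the monosubstituted vinyl group much faster than to the trisubstituted alkene and place boron on the terminal carbon, so that oxidation gives the primary C6 alcohol.

Step 3
Reactants: 4 (3R)-3,7-dimethyl-3-(triethylsilyloxy)oct-6-en-1-ol
Product: 5 (3R)-3,7-dimethyl-3-(triethylsilyloxy)oct-6-enal
Conditions: Dess–Martin periodinane, NaHCO3, CH2Cl2, 0 °C → rt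
Reagents that add atoms: none
Why: Buffered Dess–Martin oxidation of a primary alcohol stops at the aldehyde and leaves the silyl ether and the alkene alone.

Step 4
Reactants: 6 3-methylbut-1-yne
Product: 7 (E)-2-(3-methylbut-1-en-1-yl)-4,4,5,5-tetramethyl-1,3,2-dioxaborolane
Conditions: pinacolborane, Cp2Zr(H)Cl (5 mol%), Et3N (10 mol%), sealed tube, 60 °C
Reagents that add atoms: pinacolborane, B1OC(C)(C)C(C)(C)O1
Why: Zirconocene-catalysed syn-hydroboration of a terminal alkyne with pinacolborane should give the (E)-1-alkenylboronate regioselectively.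

Step 5
Reactants: 7 (E)-2-(3-methylbut-1-en-1-yl)-4,4,5,5-tetramethyl-1,3,2-dioxaborolane
Product: 8 (E)-2-(4-methylpent-2-en-1-yl)-4,4,5,5-tetramethyl-1,3,2-dioxaborolane
Conditions: BrCH2Cl, n-BuLi, THF, −78 °C → rt
Reagents that add atoms: bromochloromethane, ClCBr
Why: In this Matteson homologation chloromethyllithium adds to boron and the alkenyl group undergoes a 1,2-shift with retention of the E geometry, which gives the γ-isopropyl allylboronate.

Step 6
Reactants: 5 (3R)-3,7-dimethyl-3-(triethylsilyloxy)oct-6-enal; 8 (E)-2-(4-methylpent-2-en-1-yl)-4,4,5,5-tetramethyl-1,3,2-dioxaborolane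
Product: 9 (3S,4R,6R)-6,10-dimethyl-3-(propan-2-yl)-6-(triethylsilyloxy)undeca-1,9-dien-4-ol
Conditions: (S)-TRIP (5 mol%), 4 Å MS, toluene, −30 °C; aq. NaHCO3 work-up
Reagents that add atoms: none
Why: Chiral-phosphoric-acid-catalysed allylboration runs through a closed chair Zimmerman–Traxler transition state in which the (E)-γ-isopropyl group is equatorial, so the anti pair C6/C7 (germacrane 6R,7S) should form, while the catalyst enantiomer chosen for Si-face attack (by analogy (S)-TRIP) fixes the absolute sense and any leak appears as a separable diastereomer because C4 is already set.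

Step 7
Reactants: 9 (3S,4R,6R)-6,10-dimethyl-3-(propan-2-yl)-6-(triethylsilyloxy)undeca-1,9-dien-4-ol
Product: 11 (4R,6R,7S)-4-methyl-7-(propan-2-yl)-4-(triethylsilyloxy)non-8-ene-1,6-diol, via hydroxy aldehyde 10 (not isolated)
Conditions: O3, CH2Cl2/MeOH, pyridine, Sudan Red 7B, −78 °C; then NaBH4, −78 → 0 °C
Reagents that add atoms: ozone, [O-][O+]=O
Why: Ozone should attack the electron-rich trisubstituted alkene much faster than the monosubstituted vinyl group, so titration to the dye end point cleaves only the isopropylidene end and borohydride in the same flask reduces the aldehyde to the primary C1 alcohol (chemoselective ozonolysis with reductive work-up).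

Step 8
Reactants: 11 (4R,6R,7S)-4-methyl-7-(propan-2-yl)-4-(triethylsilyloxy)non-8-ene-1,6-diol
Product: 12 (3S,4R,6R)-9-iodo-6-methyl-3-(propan-2-yl)-6-(triethylsilyloxy)non-1-en-4-ol
Conditions: I2, PPh3, imidazole, CH2Cl2, 0 °C
Reagents that add atoms: iodine, II
Why: Appel-type iodination (Garegg–Samuelsson conditions) should convert the unhindered primary alcohol far faster than the hindered secondary one.

Step 9
Reactants: 12 (3S,4R,6R)-9-iodo-6-methyl-3-(propan-2-yl)-6-(triethylsilyloxy)non-1-en-4-ol
Product: 13 (3S,4R,6R)-6-methyl-3-(propan-2-yl)-6-(triethylsilyloxy)-10-(trimethylsilyl)undeca-1,10-dien-4-ol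
Conditions: (1-(trimethylsilyl)vinyl)magnesium bromide (3 equiv, from (1-bromovinyl)trimethylsilane and Mg), CuI (10 mol%), THF, −30 → 0 °C
Reagents that add atoms: (1-(trimethylsilyl)vinyl)magnesium bromide, C=C([Mg]Br)[Si](C)(C)C
Why: Copper-catalysed coupling of a Grignard reagent with a primary alkyl iodide forms C1–C10 and brings in C10 and C14 as an α-silylvinyl unit, with one equivalent of reagent spent on the free hydroxyl.

Step 10
Reactants: 13 (3S,4R,6R)-6-methyl-3-(propan-2-yl)-6-(triethylsilyloxy)-10-(trimethylsilyl)undeca-1,10-dien-4-ol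
Product: 14 (3S,4R,6R)-10-iodo-6-methyl-3-(propan-2-yl)-6-(triethylsilyloxy)undeca-1,10-dien-4-ol
Conditions: N-iodosuccinimide, MeCN/ClCH2CN, 0 °C
Reagents that add atoms: N-iodosuccinimide, O=C1CCC(=O)N1I
Why: Electrophilic ipso-iododesilylation of the vinylsilane (β-silicon-stabilised cation, then loss of silicon) should give the 2-iodo-1-alkene with the double bond in place and is much faster than attack on the unactivated vinyl group.

Step 11
Reactants: 14 (3S,4R,6R)-10-iodo-6-methyl-3-(propan-2-yl)-6-(triethylsilyloxy)undeca-1,10-dien-4-ol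
Product: 15 tert-butyl (3S,4R,6R)-10-iodo-6-methyl-3-(propan-2-yl)-6-(triethylsilyloxy)undeca-1,10-dien-4-yl carbonate
Conditions: Boc2O, DMAP, Et3N, MeCN, rt → 40 °C
Reagents that add atoms: di-tert-butyl dicarbonate, CC(C)(C)OC(=O)OC(=O)OC(C)(C)C
Why: DMAP-catalysed acylation of the secondary alcohol with Boc2O installs the tert-butyl carbonate that serves as the internal oxygen nucleophile in the next step.

Step 12
Reactants: 15 tert-butyl (3S,4R,6R)-10-iodo-6-methyl-3-(propan-2-yl)-6-(triethylsilyloxy)undeca-1,10-dien-4-yl carbonate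
Product: 16 (4R,5R,6R)-4-(iodomethyl)-6-[(2R)-6-iodo-2-methyl-2-(triethylsilyloxy)hept-6-en-1-yl]-5-(propan-2-yl)-1,3-dioxan-2-one
Conditions: IBr, toluene, −85 °C
Reagents that add atoms: iodine monobromide, IBr
Why: In this iodocarbonate cyclisation IBr activates the terminal alkene and the carbonate carbonyl closes a six-membered ring through a chair transition state with the C6 chain, the C7 isopropyl group and the new iodomethyl group all equatorial, which should set C8 syn to O6 and anti to the isopropyl group, while the iodoalkene is too electron-poor to react at this temperature.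

Step 13
Reactants: 16 (4R,5R,6R)-4-(iodomethyl)-6-[(2R)-6-iodo-2-methyl-2-(triethylsilyloxy)hept-6-en-1-yl]-5-(propan-2-yl)-1,3-dioxan-2-one
Product: 17 (3R,4R,6R)-10-iodo-2,6-dimethyl-3-[(2R)-oxiran-2-yl]-6-(triethylsilyloxy)undec-10-en-4-ol
Conditions: K2CO3, MeOH, 0 °C → rt
Reagents that add atoms: none
Why: Methanolysis of the cyclic carbonate frees the C8 alkoxide, which displaces the neighbouring primary iodide (3-exo-tet) to give the terminal epoxide with C8 unchanged, so that O8 is masked and only O6 is free.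

Step 14
Reactants: 17 (3R,4R,6R)-10-iodo-2,6-dimethyl-3-[(2R)-oxiran-2-yl]-6-(triethylsilyloxy)undec-10-en-4-ol; 18 4-(tert-butyldimethylsilyloxy)benzoic acid
Product: 19 (3R,4R,6R)-10-iodo-2,6-dimethyl-3-[(2R)-oxiran-2-yl]-6-(triethylsilyloxy)undec-10-en-4-yl 4-(tert-butyldimethylsilyloxy)benzoate
Conditions: EDC·HCl, DMAP, CH2Cl2, 0 °C → rt
Reagents that add atoms: none
Why: Steglich esterification acylates the only free hydroxyl (O6) under neutral conditions that should leave the epoxide and the alkenyl iodide intact, which settles the O6/O8 differentiation before C8 carries a free hydroxyl.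

Step 15
Reactants: 19 (3R,4R,6R)-10-iodo-2,6-dimethyl-3-[(2R)-oxiran-2-yl]-6-(triethylsilyloxy)undec-10-en-4-yl 4-(tert-butyldimethylsilyloxy)benzoate
Product: 21 (4R,6R,7S,8S)-8-hydroxy-4-(triethylsilyloxy)germacr-10(14)-en-6-yl 4-(tert-butyldimethylsilyloxy)benzoate, via iodohydrin 20 (not isolated)
Conditions: NiBr2·diglyme (20 mol%), 4,4′-di-tert-butyl-2,2′-bipyridine (25 mol%), NaI (50 mol%), Et3N·HCl (1.5 equiv), Mn powder (3 equiv), DMPU, 25 °C, syringe-pump addition of 19 (final 2 mM)
Reagents that add atoms: none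
Why: Proposed new method: iodide (NaI, Et3N·HCl) opens the terminal oxirane of 19 at the unhindered C9 to the iodohydrin 20, Ni(0) adds oxidatively into the C10–I bond, the nickel(I) formed abstracts iodine from C9, and the primary C9 radical is captured by the tethered alkenylnickel(II), so that reductive elimination from nickel(III) forms C9–C10 and manganese returns Ni(0). The closest known reaction types are the intermolecular nickel-catalysed, iodide-co-catalysed reductive coupling of terminal epoxides with aryl and alkenyl halides at the less substituted carbon and the intramolecular nickel cross-electrophile coupling of alkenyl halides with alkyl halides; its use to close a ten-membered carbocycle is the new element. The ring closes by C(sp3)–C(sp2) bond formation at nickel, exo with respect to C10=C14, so C14 stays outside the ring and the place of the exocyclic methylene is fixed by the C10–I bond and not by a radical addition. No stereocentre is formed: only the C9–O bond is broken, so C8 keeps the configuration set in step 12, and C4, C6 and C7 are untouched. The step needs chemoselectivity between the two electrophiles, which their different activation modes (two-electron oxidative addition at sp2 C–I, halogen abstraction at sp3 C–I) should provide, opening of the epoxide at C9, which the terminal oxirane secures, and cyclisation over oligomerisation, which slow addition at high dilution is meant to secure. The buffered medium keeps O8 protonated so that the hindered, electron-rich benzoate should not migrate from O6.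

Step 16
Reactants: 21 (4R,6R,7S,8S)-8-hydroxy-4-(triethylsilyloxy)germacr-10(14)-en-6-yl 4-(tert-butyldimethylsilyloxy)benzoate
Product: 22 (4R,6R,7S,8S)-4,8-dihydroxygermacr-10(14)-en-6-yl 4-hydroxybenzoate (CNP0293401.1)
Conditions: HF·pyridine, pyridine, THF, 0 °C → rt
Reagents that add atoms: none
Why: Buffered fluoride should cleave the aryl silyl ether and the tertiary triethylsilyl ether without acyl migration or damage to the exocyclic alkene, and gives the target.

**Compound list**

1 | (R)-(−)-linalool, (3R)-3,7-dimethylocta-1,6-dien-3-ol | CC(C)=CCC[C@@](C)(O)C=C | starting material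
2 | (3R)-3,7-dimethyl-3-(triethylsilyloxy)octa-1,6-diene | CC(C)=CCC[C@@](C)(O[Si](CC)(CC)CC)C=C | intermediate
3 | 9-[(3S)-3,7-dimethyl-3-(triethylsilyloxy)oct-6-en-1-yl]-9-borabicyclo[3.3.1]nonane | CC(C)=CCC[C@@](C)(O[Si](CC)(CC)CC)CCB1C2CCCC1CCC2 | intermediate (not isolated)
4 | (3R)-3,7-dimethyl-3-(triethylsilyloxy)oct-6-en-1-ol | CC(C)=CCC[C@@](C)(O[Si](CC)(CC)CC)CCO | intermediate
5 | (3R)-3,7-dimethyl-3-(triethylsilyloxy)oct-6-enal | CC(C)=CCC[C@@](C)(O[Si](CC)(CC)CC)CC=O | intermediate
6 | 3-methylbut-1-yne | CC(C)C#C | starting material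
7 | (E)-2-(3-methylbut-1-en-1-yl)-4,4,5,5-tetramethyl-1,3,2-dioxaborolane | CC(C)/C=C/B1OC(C)(C)C(C)(C)O1 | intermediate
8 | (E)-2-(4-methylpent-2-en-1-yl)-4,4,5,5-tetramethyl-1,3,2-dioxaborolane | CC(C)/C=C/CB1OC(C)(C)C(C)(C)O1 | intermediate
9 | (3S,4R,6R)-6,10-dimethyl-3-(propan-2-yl)-6-(triethylsilyloxy)undeca-1,9-dien-4-ol (anti; germacrane 4R,6R,7S) | CC(C)=CCC[C@@](C)(O[Si](CC)(CC)CC)C[C@@H](O)[C@@H](C(C)C)C=C | intermediate
10 | (4R,6R,7S)-6-hydroxy-4-methyl-7-(propan-2-yl)-4-(triethylsilyloxy)non-8-enal | O=CCC[C@@](C)(O[Si](CC)(CC)CC)C[C@@H](O)[C@@H](C(C)C)C=C | intermediate (not isolated)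
11 | (4R,6R,7S)-4-methyl-7-(propan-2-yl)-4-(triethylsilyloxy)non-8-ene-1,6-diol | OCCC[C@@](C)(O[Si](CC)(CC)CC)C[C@@H](O)[C@@H](C(C)C)C=C | intermediate
12 | (3S,4R,6R)-9-iodo-6-methyl-3-(propan-2-yl)-6-(triethylsilyloxy)non-1-en-4-ol | ICCC[C@@](C)(O[Si](CC)(CC)CC)C[C@@H](O)[C@@H](C(C)C)C=C | intermediate
13 | (3S,4R,6R)-6-methyl-3-(propan-2-yl)-6-(triethylsilyloxy)-10-(trimethylsilyl)undeca-1,10-dien-4-ol | C=C([Si](C)(C)C)CCC[C@@](C)(O[Si](CC)(CC)CC)C[C@@H](O)[C@@H](C(C)C)C=C | intermediate
14 | (3S,4R,6R)-10-iodo-6-methyl-3-(propan-2-yl)-6-(triethylsilyloxy)undeca-1,10-dien-4-ol | C=C(I)CCC[C@@](C)(O[Si](CC)(CC)CC)C[C@@H](O)[C@@H](C(C)C)C=C | intermediate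
15 | tert-butyl (3S,4R,6R)-10-iodo-6-methyl-3-(propan-2-yl)-6-(triethylsilyloxy)undeca-1,10-dien-4-yl carbonate | C=C(I)CCC[C@@](C)(O[Si](CC)(CC)CC)C[C@@H](OC(=O)OC(C)(C)C)[C@@H](C(C)C)C=C | intermediate
16 | (4R,5R,6R)-4-(iodomethyl)-6-[(2R)-6-iodo-2-methyl-2-(triethylsilyloxy)hept-6-en-1-yl]-5-(propan-2-yl)-1,3-dioxan-2-one (all three ring substituents equatorial) | C=C(I)CCC[C@@](C)(O[Si](CC)(CC)CC)C[C@H]1OC(=O)O[C@@H](CI)[C@@H]1C(C)C | intermediate
17 | (3R,4R,6R)-10-iodo-2,6-dimethyl-3-[(2R)-oxiran-2-yl]-6-(triethylsilyloxy)undec-10-en-4-ol | C=C(I)CCC[C@@](C)(O[Si](CC)(CC)CC)C[C@@H](O)[C@@H](C(C)C)[C@@H]1CO1 | intermediate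
18 | 4-(tert-butyldimethylsilyloxy)benzoic acid | OC(=O)c1ccc(O[Si](C)(C)C(C)(C)C)cc1 | starting material
19 | (3R,4R,6R)-10-iodo-2,6-dimethyl-3-[(2R)-oxiran-2-yl]-6-(triethylsilyloxy)undec-10-en-4-yl 4-(tert-butyldimethylsilyloxy)benzoate | C=C(I)CCC[C@@](C)(O[Si](CC)(CC)CC)C[C@@H](OC(=O)c1ccc(O[Si](C)(C)C(C)(C)C)cc1)[C@@H](C(C)C)[C@@H]2CO2 | intermediate
20 | (2R,3S,4R,6R)-2-hydroxy-1,10-diiodo-6-methyl-3-(propan-2-yl)-6-(triethylsilyloxy)undec-10-en-4-yl 4-(tert-butyldimethylsilyloxy)benzoate | C=C(I)CCC[C@@](C)(O[Si](CC)(CC)CC)C[C@@H](OC(=O)c1ccc(O[Si](C)(C)C(C)(C)C)cc1)[C@@H](C(C)C)[C@@H](O)CI | intermediate (not isolated)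
21 | (4R,6R,7S,8S)-8-hydroxy-4-(triethylsilyloxy)germacr-10(14)-en-6-yl 4-(tert-butyldimethylsilyloxy)benzoate | C=C1CCC[C@@](C)(O[Si](CC)(CC)CC)C[C@@H](OC(=O)c2ccc(O[Si](C)(C)C(C)(C)C)cc2)[C@@H](C(C)C)[C@@H](O)C1 | intermediate
22 | (4R,6R,7S,8S)-4,8-dihydroxygermacr-10(14)-en-6-yl 4-hydroxybenzoate (CNP0293401.1) | C=C1CCC[C@@](C)(O)C[C@@H](OC(=O)c2ccc(O)cc2)[C@@H](C(C)C)[C@@H](O)C1 | target

**Summary**

Total step count: 16. Longest linear sequence: 14 steps (steps 1–3 and 6–16, from 1).

Steps most likely to fail: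

1. Step 15 (Proposed new method). What may go wrong: intermolecular coupling and oligomerisation instead of ring closure, reductive loss of the β-oxygen to give a C8=C9 alkene, hydrodehalogenation of the alkenyl iodide, or acyl migration from O6 to O8.
   Fallback (known chemistry), from 19 back to 22. LiI and AcOH in THF at −20 °C open the oxirane at C9 and the iodohydrin 20 is isolated this time. TESOTf and 2,6-lutidine then give the C8 triethylsilyl ether F1. Kornblum oxidation of the primary iodide (AgBF4, DMSO, then Et3N) gives the α-silyloxy aldehyde F2. An intramolecular Nozaki–Hiyama–Kishi coupling (CrCl2, catalytic NiCl2, DMSO/THF, high dilution) of the alkenyl iodide with this aldehyde forms the same C9–C10 bond and should give the ring allylic alcohol F3 as C9 epimers, both of which are usable. ClCO2Me, pyridine and DMAP give the methyl carbonate F4. Tsuji–Mandai formate reduction (Pd(OAc)2, PBu3, HCO2H/Et3N) delivers hydride to the more substituted allyl terminus C9 and leaves C10=C14 exocyclic, giving the tris-silyl macrocycle F5. HF·pyridine as in step 16 then removes all three silyl groups and gives 22.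

2. Step 6. What may go wrong: poor facial selectivity of the catalyst with an aliphatic aldehyde that carries a quaternary β-carbon, or erosion of the anti selectivity.
   Fallback, from 5 back to 9. (R)-4-Methylpent-1-yn-3-ol (from lipase resolution of the commercial racemate) is converted with MsCl and Et3N into the mesylate F6. A Marshall–Tamaru propargylation of 5 (Pd(OAc)2, PPh3, Et2Zn, THF, −20 °C) proceeds through a chiral allenylzinc reagent, formed with inversion, and a cyclic SE2′ transition state; the reagent fixes both C6 and C7 and should give the anti-homopropargylic alcohol F7. Lindlar semihydrogenation (H2, Pd/CaCO3/Pb, quinoline) then gives 9 without touching the trisubstituted alkene.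

3. Step 7. What may go wrong: loss of chemoselectivity, with ozone also attacking the terminal vinyl group.
   Fallback, from 9 back to 11. mCPBA (1 equiv, NaHCO3, CH2Cl2, −20 °C) epoxidises only the trisubstituted alkene and gives the epoxide F8 as a mixture of epimers at the new oxirane carbon. H5IO6 in THF/H2O at 0 °C cleaves it to aldehyde 10 and acetone, and NaBH4 then gives 11.

Further compounds
F1 | step 15 | C8-O-triethylsilyl ether of iodohydrin 20 | C=C(I)CCC[C@@](C)(O[Si](CC)(CC)CC)C[C@@H](OC(=O)c1ccc(O[Si](C)(C)C(C)(C)C)cc1)[C@@H](C(C)C)[C@@H](O[Si](CC)(CC)CC)CI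
F2 | step 15 | C9 aldehyde with C8-O-triethylsilyl ether | C=C(I)CCC[C@@](C)(O[Si](CC)(CC)CC)C[C@@H](OC(=O)c1ccc(O[Si](C)(C)C(C)(C)C)cc1)[C@@H](C(C)C)[C@@H](O[Si](CC)(CC)CC)C=O
F3 | step 15 | ten-membered ring allylic alcohol with C9 hydroxyl (C9 epimers) | C=C1CCC[C@@](C)(O[Si](CC)(CC)CC)C[C@@H](OC(=O)c2ccc(O[Si](C)(C)C(C)(C)C)cc2)[C@@H](C(C)C)[C@@H](O[Si](CC)(CC)CC)C1O
F4 | step 15 | C9 methyl carbonate of F3 | C=C1CCC[C@@](C)(O[Si](CC)(CC)CC)C[C@@H](OC(=O)c2ccc(O[Si](C)(C)C(C)(C)C)cc2)[C@@H](C(C)C)[C@@H](O[Si](CC)(CC)CC)C1OC(=O)OC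
F5 | step 15 | C8-O-triethylsilyl ether of macrocycle 21 | C=C1CCC[C@@](C)(O[Si](CC)(CC)CC)C[C@@H](OC(=O)c2ccc(O[Si](C)(C)C(C)(C)C)cc2)[C@@H](C(C)C)[C@@H](O[Si](CC)(CC)CC)C1
F6 | step 6 | (R)-4-methylpent-1-yn-3-yl methanesulfonate | C#C[C@H](OS(C)(=O)=O)C(C)C
F7 | step 6 | anti-homopropargylic alcohol (alkyne analogue of 9) | CC(C)=CCC[C@@](C)(O[Si](CC)(CC)CC)C[C@@H](O)[C@@H](C(C)C)C#C
F8 | step 7 | 9,10-epoxide of 9 (epimers at the oxirane CH) | CC1(C)OC1CC[C@@](C)(O[Si](CC)(CC)CC)C[C@@H](O)[C@@H](C(C)C)C=C
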